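Chain atoms are called C1 (the =CH2 carbon) to C23 outward from the ring. The retrosynthesis cuts C10–C11 and C8–C9 in the same operation, leaving a C3 unit (C9, C10 and the C10 methyl) between two C16 halves; it then cuts C3–C4 in the head half and C11–C12 in the tail half.
Enabling feature: C9H2–C10H(CH3) is a propane-1,2-diyl unit, a primary carbon beside a methyl-bearing secondary carbon, flanked only by CH2 groups (C8, C11) and four bonds from the nearest sp2 carbon (C6). The lactate-derived (S)-bis-tosylate of propane-1,2-diol can therefore act as a chiral 1,2-bis-electrophile that is alkylated first at C9 and then, with inversion, at C10.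
Head half: the cyclohexene ring is not built; it is taken with its stereocenter from (R)-limonene, which is lithiated at the isopropenyl methyl and allylated (C3–C4) by a (Z)-C6 dichloride. The Z C5=C6 bond is the cis ring alkene of 4-methyl-5,6-dihydro-2H-pyran-2-one, released by reductive opening of that ring.
Tail half: asymmetric hydrogenation of (2E,6E)-farnesol sets C14 and C18; a Grignard/formaldehyde homologation adds C11.
Last, the head-half Grignard reagent, the C3 bis-tosylate and the tail-half Grignard reagent are joined in one flask (C8–C9, then C10–C11). Stereochemistry: ring center from limonene, Z alkene from the pyranone ring, C14 and C18 from the hydrogenation catalyst, C10 from the bis-tosylate by inversion.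
Key step: step 8

Remark: the iridium ligand enantiomer of step 4 is assumed to be the one that turns E-trialkyl alkenes into S centers (the antipode of the one leading to the 3R,7R alcohol), to be confirmed by optical rotation; the pyranone and the bis-tosylate are taken as catalogue compounds.

Step 1
Reactants: 1 4-methyl-5,6-dihydro-2H-pyran-2-one
Product: 2 (Z)-3-methylpent-2-ene-1,5-diol
Conditions: i-Bu2AlH (3.2 equiv), CH2Cl2, −78 °C to 0 °C; aq. potassium sodium tartrate
Reagents that add atoms: none
Why: 1,2-reduction of the unsaturated lactone through the lactol to the allylic diol; the C=C bond was endocyclic in the six-membered ring and no bond to it is broken, so the diol is Z, which fixes the geometry of C5=C6.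

Step 2
Reactants: 2 (Z)-3-methylpent-2-ene-1,5-diol
Product: 4 (Z)-1,5-dichloro-3-methylpent-2-ene, via bis-mesylate 3 (not isolated)
Conditions: MsCl (2.4 equiv), Et3N (3 equiv), CH2Cl2, −40 °C; then LiCl (6 equiv), DMF, 0 °C to 40 °C
Reagents that add atoms: lithium chloride [Li+].[Cl-]; methanesulfonyl chloride CS(=O)(=O)Cl (mesyl groups of 3, chloride pool)
Why: fast bis-mesylation caps both hydroxyls before one can displace the other (which would close 4-methyl-3,6-dihydro-2H-pyran), and chloride then substitutes both primary carbons by SN2 (Finkelstein-type) without SN2' transposition, so the Z alkene is kept.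

Step 3
Reactants: 5 (R)-limonene, 4 (Z)-1,5-dichloro-3-methylpent-2-ene
Product: 7 (4R)-4-[(5Z)-8-chloro-6-methylocta-1,5-dien-2-yl]-1-methylcyclohex-1-ene, via 10-lithiolimonene 6 (not isolated)
Conditions: 5 (2 equiv), n-BuLi (1.0 equiv), TMEDA (1.0 equiv), hexane, rt, 16 h; then added to 4 (1.1 equiv), THF, −78 °C to −30 °C
Reagents that add atoms: none
Why: TMEDA-assisted allylic lithiation of the isopropenyl methyl gives a symmetric 2-substituted allyllithium that alkylates by SN2 at the allylic chloride, far more reactive than the homoallylic chloride (allyl–allyl coupling as used for bisabolene-type chains), forming C3–C4; the ring stereocenter is not deprotonated and is retained.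

Step 4
Reactants: 8 (2E,6E)-farnesol
Product: 9 (3S,7S)-3,7,11-trimethyldodecan-1-ol
Conditions: H2 (50 bar), [Ir(cod)(L)][B(C6H3(CF3)2)4] (1 mol%, L = enantiopure bicyclic pyridine–phosphinite N,P ligand), CH2Cl2, rt
Reagents that add atoms: none
Why: iridium-catalyzed asymmetric hydrogenation of unfunctionalized trialkyl-substituted alkenes, which reduces all three C=C bonds and sets both new centers (C3 and C7, later C14 and C18 of the target) from the E geometry of the C2=C3 and C6=C7 bonds by catalyst control.

Step 5
Reactants: 9 (3S,7S)-3,7,11-trimethyldodecan-1-ol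
Product: 10 (3S,7S)-1-bromo-3,7,11-trimethyldodecane
Conditions: CBr4, PPh3, CH2Cl2, 0 °C to rt
Reagents that add atoms: carbon tetrabromide BrC(Br)(Br)Br
Why: Appel bromination by SN2 at the primary carbinol carbon; the remote stereocenters are untouched.

Step 6
Reactants: 10 (3S,7S)-1-bromo-3,7,11-trimethyldodecane
Product: 12 (4S,8S)-4,8,12-trimethyltridecan-1-ol, via C15 Grignard reagent 11 (not isolated)
Conditions: Mg, THF, 40 °C; then (CH2O)n, THF, 0 °C to rt; aq. NH4Cl
Reagents that add atoms: formaldehyde (from paraformaldehyde) C=O
Why: Grignard formation and addition to formaldehyde, a one-carbon homologation to the primary alcohol that adds C11 of the target.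

Step 7
Reactants: 12 (4S,8S)-4,8,12-trimethyltridecan-1-ol
Product: 13 (4S,8S)-1-bromo-4,8,12-trimethyltridecane
Conditions: CBr4, PPh3, CH2Cl2, 0 °C to rt
Reagents that add atoms: carbon tetrabromide BrC(Br)(Br)Br
Why: Appel bromination by SN2 at the primary carbon; no stereocenter is involved.

Step 8
Reactants: 7 (4R)-4-[(5Z)-8-chloro-6-methylocta-1,5-dien-2-yl]-1-methylcyclohex-1-ene, 14 (S)-propane-1,2-diyl bis(4-methylbenzenesulfonate), 13 (4S,8S)-1-bromo-4,8,12-trimethyltridecane
Product: 18 (R)-1-methyl-4-[(5Z,10S,14S,18S)-6,10,14,18,22-pentamethyltricosa-1,5-dien-2-yl]cyclohex-1-ene (target), via head-half Grignard reagent 15 (not isolated), via secondary tosylate 16 (not isolated), via tail-half Grignard reagent 17 (not isolated)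
Conditions: 7, Mg, THF, 40 °C (15); 13, Mg, THF, rt (17); 14 (1.0 equiv), CuI (10 mol%), TMEDA (20 mol%), THF, −20 °C, 15 (1.0 equiv); then LiOMe (1.0 equiv), 17 (1.6 equiv), 0 °C to rt
Reagents that add atoms: none
Why: Proposed new method: each Grignard reagent is turned by monovalent copper into an alkylcuprate that attacks a C–OTs carbon from the rear (SN2-type oxidative addition to a trivalent copper alkyl) and reductive elimination forms the C–C bond, so 15 first alkylates the primary C9–OTs of 14 to give 16, and 17 then displaces the secondary C10–OTs of 16 to form the C10–C11 bond. The closest known reaction types are the copper-catalyzed Kumada-type alkylation of primary alkyl tosylates and the CuI/TMEDA/LiOMe coupling of unactivated secondary alkyl tosylates with primary alkyl Grignard reagents, which goes with inversion; what is new is running both in sequence on one vicinal bis-tosylate with two different Grignard reagents in one flask. No ring is closed. The only new stereocenter, C10, is the lactate-derived carbon of 14 and is set by inversion in the second displacement (S tosylate to 10S, the descriptor staying S because the priorities change), while the ring center, C14 and C18 are carried through. The step needs site selectivity (C9 before C10), which the steric rate gap between a primary and a methyl-branched secondary sulfonate, the low temperature, one equivalent of 15 and the late addition of LiOMe should secure; it also needs a purely polar path at C10, which the sulfonate leaving group secures because no C10 radical forms that could racemize or cyclize 5-exo onto C5=C6. Both flanks (C8, C11) are unbranched CH2 groups and the nearest sp2 carbon is four bonds away, so neither elimination toward a stabilized alkene nor allylic transposition is favored.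

Compound list
1 | 4-methyl-5,6-dihydro-2H-pyran-2-one | CC1=CC(=O)OCC1 | starting material
2 | (Z)-3-methylpent-2-ene-1,5-diol | OC/C=C(/C)CCO | intermediate
3 | (Z)-3-methylpent-2-ene-1,5-diyl dimethanesulfonate | CS(=O)(=O)OC/C=C(/C)CCOS(C)(=O)=O | intermediate
4 | (Z)-1,5-dichloro-3-methylpent-2-ene | ClC/C=C(/C)CCCl | intermediate
5 | (R)-limonene, (4R)-1-methyl-4-(prop-1-en-2-yl)cyclohex-1-ene | C=C(C)[C@H]1CC=C(C)CC1 | starting material
6 | 10-lithiolimonene, {2-[(1R)-4-methylcyclohex-3-en-1-yl]prop-2-en-1-yl}lithium | [Li]CC(=C)[C@H]1CC=C(C)CC1 | intermediate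
7 | (4R)-4-[(5Z)-8-chloro-6-methylocta-1,5-dien-2-yl]-1-methylcyclohex-1-ene | C=C(CC/C=C(/C)CCCl)[C@H]1CC=C(C)CC1 | intermediate
8 | (2E,6E)-farnesol | CC(C)=CCC/C(C)=C/CC/C(C)=C/CO | starting material
9 | (3S,7S)-3,7,11-trimethyldodecan-1-ol | OCC[C@@H](C)CCC[C@@H](C)CCCC(C)C | intermediate
10 | (3S,7S)-1-bromo-3,7,11-trimethyldodecane | BrCC[C@@H](C)CCC[C@@H](C)CCCC(C)C | intermediate
11 | [(3S,7S)-3,7,11-trimethyldodecyl]magnesium bromide | Br[Mg]CC[C@@H](C)CCC[C@@H](C)CCCC(C)C | intermediate
12 | (4S,8S)-4,8,12-trimethyltridecan-1-ol | OCCC[C@@H](C)CCC[C@@H](C)CCCC(C)C | intermediate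
13 | (4S,8S)-1-bromo-4,8,12-trimethyltridecane | BrCCC[C@@H](C)CCC[C@@H](C)CCCC(C)C | intermediate
14 | (S)-propane-1,2-diyl bis(4-methylbenzenesulfonate) | Cc1ccc(cc1)S(=O)(=O)OC[C@H](C)OS(=O)(=O)c1ccc(C)cc1 | starting material
15 | {(3Z)-3-methyl-7-[(1R)-4-methylcyclohex-3-en-1-yl]octa-3,7-dien-1-yl}magnesium chloride | C=C(CC/C=C(/C)CC[Mg]Cl)[C@H]1CC=C(C)CC1 | intermediate
16 | (2S,6Z)-6-methyl-10-[(1R)-4-methylcyclohex-3-en-1-yl]undeca-6,10-dien-2-yl 4-methylbenzenesulfonate | C=C(CC/C=C(/C)CCC[C@H](C)OS(=O)(=O)c1ccc(C)cc1)[C@H]1CC=C(C)CC1 | intermediate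
17 | [(4S,8S)-4,8,12-trimethyltridecyl]magnesium bromide | Br[Mg]CCC[C@@H](C)CCC[C@@H](C)CCCC(C)C | intermediate
18 | (R)-1-methyl-4-[(5Z,10S,14S,18S)-6,10,14,18,22-pentamethyltricosa-1,5-dien-2-yl]cyclohex-1-ene | C=C(CC/C=C(/C)CCC[C@@H](C)CCC[C@@H](C)CCC[C@@H](C)CCCC(C)C)[C@H]1CC=C(C)CC1 | target

Total step count: 8. Longest linear sequence: 5 steps (steps 4, 5, 6, 7, 8).

Steps most likely to fail

Step 8 (Proposed new method). What may go wrong: incomplete site discrimination between the primary and the secondary sulfonate in the first stage (double alkylation by 15, or unreacted 14 meeting 17), base-induced elimination of the vicinal sulfonate, and erosion of configuration at C10 by halide exchange before the second coupling. Fallback with known chemistry, setting out from 15 and coming back at 16: CuI-catalyzed opening of (S)-methyloxirane at its CH2 by 15 should give (2S,6Z)-6-methyl-10-[(1R)-4-methylcyclohex-3-en-1-yl]undeca-6,10-dien-2-ol F1 with the lactate-type center untouched. Tosylation (TsCl, pyridine, 0 °C) should give 16, now isolated and purified. The separately run coupling of 16 with 17 (CuI, TMEDA, LiOMe, THF, 0 °C), a known reaction type that goes with inversion, should then give 18.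

Step 3. What may go wrong: loss of chemoselectivity between the allylic and the homoallylic chloride, SN2' attack, base-induced elimination of HCl to dienes, and halogen–metal exchange with homocoupling. Fallback, setting out from 2 and coming back at 7: the far terminus is masked so that the electrophile has only one reactive site. Corey–Kim chlorination (N-chlorosuccinimide, Me2S, CH2Cl2, −20 °C), selective for the allylic hydroxyl, should give (Z)-5-chloro-3-methylpent-3-en-1-ol F2. Immediate silylation (TBSCl, imidazole) should give tert-butyl{[(3Z)-5-chloro-3-methylpent-3-en-1-yl]oxy}dimethylsilane F3. Alkylation of 6 with F3 (THF, −78 °C) should give tert-butyldimethyl({(3Z)-3-methyl-7-[(1R)-4-methylcyclohex-3-en-1-yl]octa-3,7-dien-1-yl}oxy)silane F4. Bu4NF should give (3Z)-3-methyl-7-[(1R)-4-methylcyclohex-3-en-1-yl]octa-3,7-dien-1-ol F5, and PPh3 with N-chlorosuccinimide should convert F5 into 7.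

Step 4. What may go wrong: insufficient facial selectivity at one of the two E alkenes, which would give diastereomeric tails that cannot be separated at any later stage, or incomplete reduction. Fallback, setting out from 14 and coming back at 13, so that steps 4 to 7 are bypassed: both tail centers are taken from the lactate pool by stepwise invertive couplings of isolated secondary tosylates. Li2CuCl4-catalyzed coupling of vinylmagnesium bromide with the primary tosylate of 14 should give (S)-pent-4-en-2-yl 4-methylbenzenesulfonate F6, which is also the tosylate of commercial (S)-pent-4-en-2-ol. Coupling of F6 with 4-methylpentylmagnesium bromide F7 (CuI, TMEDA, LiOMe) should give, with inversion, (S)-4,8-dimethylnon-1-ene F8. Radical anti-Markovnikov addition of HBr (dibenzoyl peroxide, hexane, 0 °C) should give (S)-1-bromo-4,8-dimethylnonane F9. Its Grignard reagent [(S)-4,8-dimethylnonyl]magnesium bromide F10 and a second portion of F6 should give (4S,8S)-4,8,12-trimethyltridec-1-ene F11, and a second radical HBr addition should give 13.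

Further compounds
F1 | step 8 | (2S,6Z)-6-methyl-10-[(1R)-4-methylcyclohex-3-en-1-yl]undeca-6,10-dien-2-ol | C=C(CC/C=C(/C)CCC[C@H](C)O)[C@H]1CC=C(C)CC1
F2 | step 3 | (Z)-5-chloro-3-methylpent-3-en-1-ol | ClC/C=C(/C)CCO
F3 | step 3 | tert-butyl{[(3Z)-5-chloro-3-methylpent-3-en-1-yl]oxy}dimethylsilane | ClC/C=C(/C)CCO[Si](C)(C)C(C)(C)C
F4 | step 3 | tert-butyldimethyl({(3Z)-3-methyl-7-[(1R)-4-methylcyclohex-3-en-1-yl]octa-3,7-dien-1-yl}oxy)silane | C=C(CC/C=C(/C)CCO[Si](C)(C)C(C)(C)C)[C@H]1CC=C(C)CC1
F5 | step 3 | (3Z)-3-methyl-7-[(1R)-4-methylcyclohex-3-en-1-yl]octa-3,7-dien-1-ol | C=C(CC/C=C(/C)CCO)[C@H]1CC=C(C)CC1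
F6 | step 4 | (S)-pent-4-en-2-yl 4-methylbenzenesulfonate | C=CC[C@H](C)OS(=O)(=O)c1ccc(C)cc1
F7 | step 4 | 4-methylpentylmagnesium bromide | Br[Mg]CCCC(C)C
F8 | step 4 | (S)-4,8-dimethylnon-1-ene | C=CC[C@@H](C)CCCC(C)C
F9 | step 4 | (S)-1-bromo-4,8-dimethylnonane | BrCCC[C@@H](C)CCCC(C)C
F10 | step 4 | [(S)-4,8-dimethylnonyl]magnesium bromide | Br[Mg]CCC[C@@H](C)CCCC(C)C
F11 | step 4 | (4S,8S)-4,8,12-trimethyltridec-1-ene | C=CC[C@@H](C)CCC[C@@H](C)CCCC(C)C
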